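**Retrosynthetic overview**
- The depside is cut last at the aryl ester C(=O)–O bond, giving a ring A acid (side-chain ketone masked as a dioxolane) and the C4 phenol of a ring B benzyl ester; hydrogenolysis of the benzyl ester ends the route.
- The route rests on ring B: CO2H at C1, OMe at C2, the depside oxygen at C4 and pentyl at C6, with the C2 and C4 oxygens differentiated. The ring is built from 1,1-dimethoxy-3-(trimethylsilyloxy)buta-1,3-diene and benzyl oct-2-ynoate by Diels-Alder reaction and aromatization (bonds C1–C2 and C5–C6), which delivers C2 as OMe and C4 as free OH.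
- The diene comes from acetyl chloride and 1,1-dichloroethene in three steps; the ynoate comes from oct-2-ynoic acid.
- Ring A is bought as methyl 2,4-dimethoxy-6-methylbenzoate; its 2-oxoheptyl chain is made by lateral lithiation and Weinreb acylation (benzylic CH2 to ketone carbon).
- Ring order: ring B is the only ring formed (step 5); the target has no stereocentre.

Key step: step 5

Remark: the side-chain ketone is carried as its 1,3-dioxolane from step 8 to step 11, because a free 2-(2-oxoalkyl)benzoic acid is expected to close to the 3-alkylisocoumarin when its carboxyl group is activated; LDA is taken as a commercial solution.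

**Step 1**
Reactants: 1 acetyl chloride; 2 1,1-dichloroethene
Product: 4 4,4-dichlorobut-3-en-2-one, via 4,4,4-trichlorobutan-2-one 3 (not isolated)
Conditions: AlCl3 (1.1 equiv), CH2Cl2, 0 °C to rt; ice/H2O; steam distillation
Reagents that add atoms: none
Why: Friedel-Crafts-type acylation of the CH2 end of the chloroalkene by the acylium ion gives trichloro ketone 3, whose acidic alpha-hydrogen allows ready loss of HCl to the conjugated dichloroenone.

**Step 2**
Reactants: 4 4,4-dichlorobut-3-en-2-one
Product: 5 4,4-dimethoxybut-3-en-2-one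
Conditions: NaOMe (2.2 equiv), MeOH, 0 °C to rt; filtration, vacuum distillation
Reagents that add atoms: sodium methoxide, [Na+].[O-]C
Why: Two successive addition-elimination (vinylic substitution) events at the beta carbon of the enone replace both chlorides by methoxide and give the push-pull ketene acetal.

**Step 3**
Reactants: 5 4,4-dimethoxybut-3-en-2-one
Product: 6 1,1-dimethoxy-3-(trimethylsilyloxy)buta-1,3-diene
Conditions: Me3SiCl, Et3N, ZnCl2 (cat.), benzene, rt to 40 °C; filtration under Ar, vacuum distillation
Reagents that add atoms: chlorotrimethylsilane, C[Si](C)(C)Cl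
Why: Soft enolisation of the methyl ketone, the only enolisable position, and O-silylation give the 2-silyloxydiene, as in the standard preparation of silyloxydienes.

**Step 4**
Reactants: 7 oct-2-ynoic acid
Product: 8 benzyl oct-2-ynoate
Conditions: BnBr, K2CO3, DMF, rt
Reagents that add atoms: benzyl bromide, BrCc1ccccc1
Why: SN2 O-alkylation of the carboxylate installs an ester that survives the cycloaddition and the depside coupling and is removable at the end by neutral hydrogenolysis.

**Step 5**
Reactants: 6 1,1-dimethoxy-3-(trimethylsilyloxy)buta-1,3-diene; 8 benzyl oct-2-ynoate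
Product: 11 benzyl 4-hydroxy-2-methoxy-6-pentylbenzoate, via cyclohexadiene cycloadduct 9 (not isolated), via aryl trimethylsilyl ether 10 (not isolated)
Conditions: 6 (2 equiv), neat or minimal toluene, 110–120 °C, sealed tube, Ar; then 1 M HCl (aq), THF, rt
Reagents that add atoms: none
Why: Normal-electron-demand (4+2) cycloaddition of the doubly donor-substituted diene 6 to ynoate 8, the established Diels-Alder/aromatization route from 1,1-dialkoxy-3-silyloxybutadienes and 2-alkynoates to 2-alkoxy-4-hydroxy-6-alkylbenzoates, should pass through a concerted but strongly asynchronous transition state in which the C5–C6 bond of ring B (diene CH2 terminus to the pentyl-bearing beta carbon) runs ahead of the C1–C2 bond (ketene acetal carbon to the ester-bearing alpha carbon). Ring B is thus closed intermolecularly by two new C–C bonds in one cycloaddition, giving 1,4-cyclohexadiene 9 with a ketal carbon beside the ester-bearing carbon and a silyl enol ether. No stereocentre is present in 9 and none is created, so no stereocontrol is required. Loss of one methanol from 9 (methoxide leaves from the ketal carbon, a proton from the ring CH2) gives aromatic silyl ether 10, and the aqueous acid work-up cleaves the O–Si bond to the free C4 phenol while the C2 oxygen stays methylated. The only selectivity needed is regioselectivity, and it is secured by matched polarisation: both the 1,1-dimethoxy and the 3-silyloxy donors put the largest HOMO coefficient on the diene CH2 terminus, and the ester puts the largest LUMO coefficient on the beta carbon of 8. The benzyl ester is inert to the heat and to the dilute acid.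

**Step 6**
Reactants: 12 hexanoyl chloride
Product: 13 N-methoxy-N-methylhexanamide
Conditions: MeNH(OMe)·HCl, Et3N (2.2 equiv), CH2Cl2, 0 °C to rt
Reagents that add atoms: N,O-dimethylhydroxylamine hydrochloride, CNOC.Cl
Why: Simple N-acylation of the hydroxylamine by the acid chloride gives the Weinreb amide.

**Step 7**
Reactants: 14 methyl 2,4-dimethoxy-6-methylbenzoate; 13 N-methoxy-N-methylhexanamide
Product: 17 methyl 2,4-dimethoxy-6-(2-oxoheptyl)benzoate, via lateral benzyllithium 15 (not isolated), via tetrahedral lithium aminal alkoxide 16 (not isolated)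
Conditions: LiN(iPr)2 (LDA, 2 equiv), THF, −78 °C; then 13, −78 to −40 °C; sat. NH4Cl (aq)
Reagents that add atoms: none
Why: Ester-assisted lateral (benzylic) lithiation of the ortho-toluate gives anion 15, which adds to the Weinreb amide to form chelated adduct 16 that releases the ketone only on quench, so neither over-addition nor proton transfer from formed ketone should interfere (Weinreb ketone synthesis).

**Step 8**
Reactants: 17 methyl 2,4-dimethoxy-6-(2-oxoheptyl)benzoate
Product: 18 methyl 2,4-dimethoxy-6-[(2-pentyl-1,3-dioxolan-2-yl)methyl]benzoate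
Conditions: Me3SiOCH2CH2OSiMe3, Me3SiOTf (cat.), CH2Cl2, −78 to −20 °C; pyridine, NaHCO3 (aq)
Reagents that add atoms: 1,2-bis(trimethylsilyloxy)ethane, C[Si](C)(C)OCCO[Si](C)(C)C
Why: Noyori ketalisation under aprotic conditions at low temperature, driven by formation of hexamethyldisiloxane, should mask the ketone without the heat and protic acid that would promote enol-lactonisation onto the ortho ester to give the isocoumarin.

**Step 9**
Reactants: 18 methyl 2,4-dimethoxy-6-[(2-pentyl-1,3-dioxolan-2-yl)methyl]benzoate
Product: 19 2,4-dimethoxy-6-[(2-pentyl-1,3-dioxolan-2-yl)methyl]benzoic acid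
Conditions: KOH, DMSO/H2O, 90 °C; then 0.5 M HCl to pH 3–4 at 0 °C, immediate extraction (EtOAc), used without storage
Reagents that add atoms: potassium hydroxide, [K+].[OH-]
Why: Saponification of the hindered di-ortho-substituted methyl ester needs hot hydroxide, which the base-stable ketal tolerates now that no enolisable ketone is present, and cold acidification only to pH 3–4 should keep the dioxolane intact.

**Step 10**
Reactants: 19 2,4-dimethoxy-6-[(2-pentyl-1,3-dioxolan-2-yl)methyl]benzoic acid; 11 benzyl 4-hydroxy-2-methoxy-6-pentylbenzoate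
Product: 20 benzyl 4-({2,4-dimethoxy-6-[(2-pentyl-1,3-dioxolan-2-yl)methyl]benzoyl}oxy)-2-methoxy-6-pentylbenzoate
Conditions: DCC, DMAP (cat.), CH2Cl2, 0 °C to rt
Reagents that add atoms: none
Why: Steglich esterification transfers the carbodiimide-activated acyl group through DMAP to the only free hydroxyl of 11 under neutral conditions that spare the ketal and the benzyl ester, and with the ketone masked the activated carboxyl cannot be trapped by its enol.

**Step 11**
Reactants: 20 benzyl 4-({2,4-dimethoxy-6-[(2-pentyl-1,3-dioxolan-2-yl)methyl]benzoyl}oxy)-2-methoxy-6-pentylbenzoate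
Product: 21 benzyl 4-{[2,4-dimethoxy-6-(2-oxoheptyl)benzoyl]oxy}-2-methoxy-6-pentylbenzoate
Conditions: 1 M HCl (aq), THF, rt
Reagents that add atoms: water, O
Why: Acid-catalysed ketal hydrolysis in a large excess of water should regenerate the ketone, while the aryl ester and the benzyl ester need much harsher acid or base to cleave.

**Step 12**
Reactants: 21 benzyl 4-{[2,4-dimethoxy-6-(2-oxoheptyl)benzoyl]oxy}-2-methoxy-6-pentylbenzoate
Product: 22 4-{[2,4-dimethoxy-6-(2-oxoheptyl)benzoyl]oxy}-2-methoxy-6-pentylbenzoic acid
Conditions: H2 (1 atm), Pd/C (10% palladium on carbon), EtOAc, rt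
Reagents that add atoms: none
Why: Catalytic hydrogenolysis of the benzylic C–O bond frees the carboxylic acid and leaves the aryl ester, the dialkyl ketone and the methyl ethers untouched.

**Compound list**
1 | acetyl chloride | CC(=O)Cl | starting material
2 | 1,1-dichloroethene | C=C(Cl)Cl | starting material
3 | 4,4,4-trichlorobutan-2-one | CC(=O)CC(Cl)(Cl)Cl | intermediate
4 | 4,4-dichlorobut-3-en-2-one | CC(=O)C=C(Cl)Cl | intermediate
5 | 4,4-dimethoxybut-3-en-2-one | CC(=O)C=C(OC)OC | intermediate
6 | 1,1-dimethoxy-3-(trimethylsilyloxy)buta-1,3-diene | COC(OC)=CC(=C)O[Si](C)(C)C | intermediate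
7 | oct-2-ynoic acid | CCCCCC#CC(=O)O | starting material
8 | benzyl oct-2-ynoate | CCCCCC#CC(=O)OCc1ccccc1 | intermediate
9 | benzyl 6,6-dimethoxy-2-pentyl-4-(trimethylsilyloxy)cyclohexa-1,4-diene-1-carboxylate | CCCCCC1=C(C(=O)OCc2ccccc2)C(OC)(OC)C=C(O[Si](C)(C)C)C1 | intermediate
10 | benzyl 2-methoxy-6-pentyl-4-(trimethylsilyloxy)benzoate | CCCCCc1cc(O[Si](C)(C)C)cc(OC)c1C(=O)OCc1ccccc1 | intermediate
11 | benzyl 4-hydroxy-2-methoxy-6-pentylbenzoate | CCCCCc1cc(O)cc(OC)c1C(=O)OCc1ccccc1 | intermediate
12 | hexanoyl chloride | CCCCCC(=O)Cl | starting material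
13 | N-methoxy-N-methylhexanamide | CCCCCC(=O)N(C)OC | intermediate
14 | methyl 2,4-dimethoxy-6-methylbenzoate | COC(=O)c1c(C)cc(OC)cc1OC | starting material
15 | [3,5-dimethoxy-2-(methoxycarbonyl)benzyl]lithium | [Li]Cc1cc(OC)cc(OC)c1C(=O)OC | intermediate
16 | lithium 1-[3,5-dimethoxy-2-(methoxycarbonyl)phenyl]-2-[methoxy(methyl)amino]heptan-2-olate (racemic) | CCCCCC(O[Li])(Cc1cc(OC)cc(OC)c1C(=O)OC)N(C)OC | intermediate
17 | methyl 2,4-dimethoxy-6-(2-oxoheptyl)benzoate | CCCCCC(=O)Cc1cc(OC)cc(OC)c1C(=O)OC | intermediate
18 | methyl 2,4-dimethoxy-6-[(2-pentyl-1,3-dioxolan-2-yl)methyl]benzoate | CCCCCC1(Cc2cc(OC)cc(OC)c2C(=O)OC)OCCO1 | intermediate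
19 | 2,4-dimethoxy-6-[(2-pentyl-1,3-dioxolan-2-yl)methyl]benzoic acid | CCCCCC1(Cc2cc(OC)cc(OC)c2C(=O)O)OCCO1 | intermediate
20 | benzyl 4-({2,4-dimethoxy-6-[(2-pentyl-1,3-dioxolan-2-yl)methyl]benzoyl}oxy)-2-methoxy-6-pentylbenzoate | CCCCCC1(Cc2cc(OC)cc(OC)c2C(=O)Oc2cc(CCCCC)c(C(=O)OCc3ccccc3)c(OC)c2)OCCO1 | intermediate
21 | benzyl 4-{[2,4-dimethoxy-6-(2-oxoheptyl)benzoyl]oxy}-2-methoxy-6-pentylbenzoate | CCCCCC(=O)Cc1cc(OC)cc(OC)c1C(=O)Oc1cc(CCCCC)c(C(=O)OCc2ccccc2)c(OC)c1 | intermediate
22 | 4-{[2,4-dimethoxy-6-(2-oxoheptyl)benzoyl]oxy}-2-methoxy-6-pentylbenzoic acid (CNP0169128.0) | CCCCCC(=O)Cc1cc(OC)cc(OC)c1C(=O)Oc1cc(CCCCC)c(C(=O)O)c(OC)c1 | target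

**Totals**
Total step count: 12. Longest linear sequence: 7 steps (1, 2, 3, 5, 10, 11, 12; the ring A branch 6, 7, 8, 9, 10, 11, 12 is equally long).

**Steps most likely to fail**

1. Step 5. The beta-alkyl ynoate is a weakly activated dienophile, so the cycloaddition may be slower than thermal decomposition or adventitious desilylation of the diene. The fallback changes the dienophile class from an alkyne to a more reactive allene. It sets out from hexanoyl chloride 12 (diene 6 is kept) and rejoins the route at phenol 11. Hexanoyl chloride 12 is dehydrochlorinated with Et3N in CH2Cl2 at 0 °C to butylketene F1 in the presence of benzyl (triphenylphosphoranylidene)acetate. Wittig reaction at the ketene carbonyl should give the allenic ester benzyl octa-2,3-dienoate F2 (racemic). Its conjugated C2=C3 bond should add diene 6 near room temperature with the same orientation (diene CH2 to the central allene carbon) to give benzyl 2,2-dimethoxy-6-pentylidene-4-(trimethylsilyloxy)cyclohex-3-ene-1-carboxylate F3, which is not isolated. Dilute acid should then cause loss of methanol and migration of the exocyclic double bond into the ring, giving silyl ether 10 and, after desilylation, phenol 11.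

2. Step 11. The oxocarbenium ion formed on opening the dioxolane sits five atoms from the depside carbonyl oxygen; neighbouring-group capture could expel the ring B phenol and close an isocoumarin, cleaving the depside. The fallback unmasks the ketone by neutral oxidative cleavage of a C=C bond instead of acid hydrolysis. It sets out from keto ester 17 and rejoins at 21. Wittig methylenation of 17 (methyltriphenylphosphonium bromide, KOtBu, THF, 0 °C) should give methyl 2,4-dimethoxy-6-(2-methylideneheptyl)benzoate F6. Saponification with KOH in refluxing EtOH/H2O (protic medium, so that the skipped alkene does not migrate into conjugation) should give 2,4-dimethoxy-6-(2-methylideneheptyl)benzoic acid F7. DCC/DMAP coupling with phenol 11 should give benzyl 4-{[2,4-dimethoxy-6-(2-methylideneheptyl)benzoyl]oxy}-2-methoxy-6-pentylbenzoate F8. Ozonolysis (O3, CH2Cl2/MeOH, −78 °C, Sudan Red 7B as end-point indicator, then Me2S) should cleave the 1,1-disubstituted alkene faster than the acylated arenes and deliver 21 directly.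

3. Step 10. Acyl transfer from the di-ortho-substituted acid may be slow enough for O-to-N acyl migration to the N-acylurea to take over, and acid 19 may isomerise by intramolecular opening of its ketal before it is activated. The fallback replaces in-situ carbodiimide dehydration by an isolated acyl fluoride and a preformed phenoxide. It sets out from acid 19 and rejoins at 20. Acid 19 with cyanuric fluoride and pyridine in CH2Cl2 at −20 °C should give 2,4-dimethoxy-6-[(2-pentyl-1,3-dioxolan-2-yl)methyl]benzoyl fluoride F4, a small, HCl-free acyl donor compatible with the ketal. Phenol 11 is converted with NaH in THF at 0 °C into sodium 4-[(benzyloxy)carbonyl]-3-methoxy-5-pentylphenolate F5, and addition of F4 should give depside 20.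

**Further compounds**
F1 | step 5 | butylketene | CCCCC=C=O
F2 | step 5 | benzyl octa-2,3-dienoate (racemic) | CCCCC=C=CC(=O)OCc1ccccc1
F3 | step 5 | benzyl 2,2-dimethoxy-6-pentylidene-4-(trimethylsilyloxy)cyclohex-3-ene-1-carboxylate (racemic, alkene geometry not defined) | CCCCC=C1CC(O[Si](C)(C)C)=CC(OC)(OC)C1C(=O)OCc1ccccc1
F4 | step 10 | 2,4-dimethoxy-6-[(2-pentyl-1,3-dioxolan-2-yl)methyl]benzoyl fluoride | CCCCCC1(Cc2cc(OC)cc(OC)c2C(F)=O)OCCO1
F5 | step 10 | sodium 4-[(benzyloxy)carbonyl]-3-methoxy-5-pentylphenolate | CCCCCc1cc([O-])cc(OC)c1C(=O)OCc1ccccc1.[Na+]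
F6 | step 11 | methyl 2,4-dimethoxy-6-(2-methylideneheptyl)benzoate | CCCCCC(=C)Cc1cc(OC)cc(OC)c1C(=O)OC
F7 | step 11 | 2,4-dimethoxy-6-(2-methylideneheptyl)benzoic acid | CCCCCC(=C)Cc1cc(OC)cc(OC)c1C(=O)O
F8 | step 11 | benzyl 4-{[2,4-dimethoxy-6-(2-methylideneheptyl)benzoyl]oxy}-2-methoxy-6-pentylbenzoate | CCCCCC(=C)Cc1cc(OC)cc(OC)c1C(=O)Oc1cc(CCCCC)c(C(=O)OCc2ccccc2)c(OC)c1
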